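**Retrosynthetic overview**
1. Floranol 18 comes from its tris-MOM ether 17 by acetal cleavage in the last step.
2. 17 is cut at C2–C1′ (ring C to ring B) and at C3–OH together, giving the achiral chromone 11 and 1-bromo-2-(methoxymethoxy)benzene 12. One telescoped operation transfers the aryl group to C2 under Rh catalysis, traps the enolate at O4 as a silyl enol ether and oxygenates C3.
3. Enabling feature: in ring C of 11, O1–C2=C3–C4=O4 is a vinylogous ester. C2 is its β-carbon (aryl acceptor) and C3 its α-carbon, which after aryl transfer is the nucleophilic carbon of a C3=C4–O4Si enol ether and takes the hydroxyl anti to the new aryl group.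
4. 11 comes from salicylaldehyde 7 (acetylide addition, oxidation, amine-mediated 6-endo closure of ring C through O1–C2). 7 comes from phenol 4 (O-tert-prenylation and aromatic Claisen for the C8 prenyl, then ortho-formylation). 4 comes from 2-methoxyresorcinol 1 (MOM protection, C–H borylation and oxidation to install the future O1).
5. Ring order: ring A is bought with 1 and fully substituted first, ring C is closed in step 6, and ring B arrives intact in step 7.

Key step: step 7

Remark: (S)-BINAP is chosen because Rh/BINAP aryl additions to cyclic enones and 4-quinolones give this sense of induction (the antipodal ligand would be used if it proved opposite); 12 and the carbonate reagent of step 3 are taken as purchasable.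

**Step 1**
Reactants: 1 2-methoxyresorcinol
Product: 2 2-methoxy-1,3-bis(methoxymethoxy)benzene
Conditions: MOMCl (2.5 equiv), iPr2NEt, CH2Cl2, 0 → 20 °C
Reagents that add atoms: chloromethyl methyl ether, COCCl
Why: O-alkylation of both phenols gives MOM ethers, which should survive the bases, organometallics and oxidants of steps 2–7 and are removed together with the ring-B MOM group in step 8.

**Step 2**
Reactants: 2 2-methoxy-1,3-bis(methoxymethoxy)benzene
Product: 4 4-methoxy-3,5-bis(methoxymethoxy)phenol, via aryl pinacolboronate 3 (not isolated)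
Conditions: [Ir(OMe)(cod)]2 (1.5 mol%), dtbpy, B2pin2 (0.6 equiv), THF, 80 °C; then 30% H2O2, aq. NaOH, 0 °C
Reagents that add atoms: hydrogen peroxide, OO
Why: Sterically controlled iridium-catalysed aromatic C–H borylation should occur at C5, the only C–H without an ortho substituent, and peroxide oxidation of the C–B bond gives the phenol that becomes O1, set apart from the two MOM-protected oxygens.

**Step 3**
Reactants: 4 4-methoxy-3,5-bis(methoxymethoxy)phenol
Product: 6 4-methoxy-3,5-bis(methoxymethoxy)-2-(3-methylbut-2-en-1-yl)phenol, via tert-prenyl aryl ether 5 (not isolated)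
Conditions: tert-butyl 2-methylbut-3-en-2-yl carbonate (1.3 equiv), Pd(PPh3)4 (2 mol%), THF, 0 → 20 °C; silica plug; toluene, 110 °C
Reagents that add atoms: tert-butyl 2-methylbut-3-en-2-yl carbonate, CC(C)(C)OC(=O)OC(C)(C)C=C
Why: Tsuji–Trost O-allylation at the tertiary terminus of the 1,1-dimethyl-π-allylpalladium complex is followed by aromatic Claisen rearrangement, which, with the para position blocked by OMe and two equivalent ortho positions, can only give the ortho C-prenyl phenol.

**Step 4**
Reactants: 6 4-methoxy-3,5-bis(methoxymethoxy)-2-(3-methylbut-2-en-1-yl)phenol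
Product: 7 2-hydroxy-5-methoxy-4,6-bis(methoxymethoxy)-3-(3-methylbut-2-en-1-yl)benzaldehyde
Conditions: MgCl2 (anhydrous), Et3N, (CH2O)n, MeCN, reflux
Reagents that add atoms: paraformaldehyde (as formaldehyde), C=O
Why: In the magnesium-mediated ortho-formylation (Casnati–Skattebøl) the magnesium phenoxide delivers formaldehyde to the only free ortho carbon and a second formaldehyde oxidises the benzylic alkoxide, under basic conditions that should leave MOM ethers and the prenyl olefin untouched.

**Step 5**
Reactants: 7 2-hydroxy-5-methoxy-4,6-bis(methoxymethoxy)-3-(3-methylbut-2-en-1-yl)benzaldehyde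
Product: 8 1-[2-hydroxy-5-methoxy-4,6-bis(methoxymethoxy)-3-(3-methylbut-2-en-1-yl)phenyl]prop-2-yn-1-ol (racemic, used crude)
Conditions: ethynylmagnesium bromide (3 equiv), THF, 0 → 20 °C; then H2O (Rochelle salt work-up)
Reagents that add atoms: ethynylmagnesium bromide, C#C[Mg]Br
Why: Grignard 1,2-addition of the acetylide to the aldehyde follows deprotonation of the phenol by the first equivalent, and the new carbinol centre is racemic and is destroyed in step 6.

**Step 6**
Reactants: 8 1-[2-hydroxy-5-methoxy-4,6-bis(methoxymethoxy)-3-(3-methylbut-2-en-1-yl)phenyl]prop-2-yn-1-ol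
Product: 11 6-methoxy-5,7-bis(methoxymethoxy)-8-(3-methylbut-2-en-1-yl)-4H-chromen-4-one, via ynone 9 (not isolated), via diethylaminoenone 10 (not isolated)
Conditions: activated MnO2, CH2Cl2, 20 °C; filter; Et2NH (1.2 equiv), EtOH, 20 °C; then AcOH (cat.), 50 °C
Reagents that add atoms: none
Why: MnO2 oxidation of the benzylic-propargylic alcohol, aza-Michael addition of Et2NH to the ynone and 6-endo-trig addition–elimination of the ortho phenol onto the β-aminoenone should close the pyranone ring C as the chromone, the amine detour excluding the 5-exo-dig closure.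

**Step 7**
Reactants: 11 6-methoxy-5,7-bis(methoxymethoxy)-8-(3-methylbut-2-en-1-yl)-4H-chromen-4-one; 12 1-bromo-2-(methoxymethoxy)benzene
Product: 17 (2R,3R)-3-hydroxy-6-methoxy-5,7-bis(methoxymethoxy)-2-[2-(methoxymethoxy)phenyl]-8-(3-methylbut-2-en-1-yl)-2,3-dihydro-4H-chromen-4-one, via aryllithium 13 (not isolated), via arylzinc chloride 14 (not isolated), via silyl enol ether 15 (not isolated), via siloxy epoxide 16 (not isolated)
Conditions: 12, n-BuLi, THF, −78 °C, then ZnCl2, −78 → 20 °C; 11, [RhCl((S)-binap)]2 (5 mol% Rh), Me3SiCl (2 equiv), THF, 20 °C; pentane, filtration (Celite), evaporation; DMDO (1.05 equiv, titrated), acetone/CH2Cl2, −78 → −40 °C; AcOH/H2O/THF, 0 °C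
Reagents that add atoms: dimethyldioxirane (DMDO), CC1(C)OO1
Why: Proposed new method: arylzinc 14 transmetalates to the (S)-BINAP–Rh(I) centre, the aryl–Rh bond inserts the C2=C3 bond of 11 with the aryl going to C2, and Me3SiCl silylates the oxa-π-allyl rhodium enolate at O4 to release enol silane 15 and Rh–Cl; dimethyldioxirane then epoxidises C3=C4 of 15 and hydrolysis of siloxy-oxirane 16 gives the α-ketol. The closest known reaction types are the Rh/BINAP-catalysed asymmetric 1,4-addition of arylzinc chlorides with Me3SiCl to 4-quinolones and 2,3-dihydro-4-pyridones, the Rh-catalysed asymmetric 1,4-addition of arylboronic acids to chromones, and the Rubottom oxidation of flavanone enol silanes; new is the zinc/silyl chloride variant on a chromone and its telescoping with the oxidation. No ring of the target is closed (ring C stays intact; the transient oxirane forms by concerted oxygen transfer and is opened again). C2 is set by the catalyst (enantioface selection in the insertion, (S)-BINAP being expected to give the 2S enol silane), and C3 by the substrate, the dioxirane attacking the enol ether face anti to the C2 aryl group to give the 2,3-trans ketol, which is also the thermodynamically favoured diastereomer. The step needs 1,4- over 1,2-arylation, secured by the aryl–Rh species (not the ketone-inert arylzinc) being the carbon nucleophile; ortho connectivity in ring B, fixed by the C–Br position of 12; and oxidation of the enol ether in preference to the prenyl olefin, secured by the much higher nucleophilicity of the O-silylated, arene-conjugated C3=C4 bond and one titrated equivalent of oxidant at −78 °C.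

**Step 8**
Reactants: 17 (2R,3R)-3-hydroxy-6-methoxy-5,7-bis(methoxymethoxy)-2-[2-(methoxymethoxy)phenyl]-8-(3-methylbut-2-en-1-yl)-2,3-dihydro-4H-chromen-4-one
Product: 18 floranol
Conditions: HCl (2 M) in MeOH/THF, 40 °C
Reagents that add atoms: none
Why: Acid-catalysed acetal exchange to dimethoxymethane removes the three phenolic MOM groups under conditions of the kind tolerated by C-prenylated flavonoids, C2 and C3 are not involved, and the 2,3-trans ketol is the thermodynamic isomer.

**Compound list**
1 | 2-methoxyresorcinol (2-methoxybenzene-1,3-diol) | COc1c(O)cccc1O | starting material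
2 | 2-methoxy-1,3-bis(methoxymethoxy)benzene | COc1c(OCOC)cccc1OCOC | intermediate
3 | 2-[4-methoxy-3,5-bis(methoxymethoxy)phenyl]-4,4,5,5-tetramethyl-1,3,2-dioxaborolane | COc1c(OCOC)cc(B2OC(C)(C)C(C)(C)O2)cc1OCOC | intermediate
4 | 4-methoxy-3,5-bis(methoxymethoxy)phenol | COc1c(OCOC)cc(O)cc1OCOC | intermediate
5 | 2-methoxy-1,3-bis(methoxymethoxy)-5-[(2-methylbut-3-en-2-yl)oxy]benzene | COc1c(OCOC)cc(OC(C)(C)C=C)cc1OCOC | intermediate
6 | 4-methoxy-3,5-bis(methoxymethoxy)-2-(3-methylbut-2-en-1-yl)phenol | COc1c(OCOC)c(CC=C(C)C)c(O)cc1OCOC | intermediate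
7 | 2-hydroxy-5-methoxy-4,6-bis(methoxymethoxy)-3-(3-methylbut-2-en-1-yl)benzaldehyde | COc1c(OCOC)c(CC=C(C)C)c(O)c(C=O)c1OCOC | intermediate
8 | 1-[2-hydroxy-5-methoxy-4,6-bis(methoxymethoxy)-3-(3-methylbut-2-en-1-yl)phenyl]prop-2-yn-1-ol (racemic) | COc1c(OCOC)c(CC=C(C)C)c(O)c(C(O)C#C)c1OCOC | intermediate
9 | 1-[2-hydroxy-5-methoxy-4,6-bis(methoxymethoxy)-3-(3-methylbut-2-en-1-yl)phenyl]prop-2-yn-1-one | COc1c(OCOC)c(CC=C(C)C)c(O)c(C(=O)C#C)c1OCOC | intermediate
10 | (2E)-3-(diethylamino)-1-[2-hydroxy-5-methoxy-4,6-bis(methoxymethoxy)-3-(3-methylbut-2-en-1-yl)phenyl]prop-2-en-1-one | COc1c(OCOC)c(CC=C(C)C)c(O)c(C(=O)/C=C/N(CC)CC)c1OCOC | intermediate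
11 | 6-methoxy-5,7-bis(methoxymethoxy)-8-(3-methylbut-2-en-1-yl)-4H-chromen-4-one | COc1c(OCOC)c(CC=C(C)C)c2c(c1OCOC)c(=O)cco2 | intermediate
12 | 1-bromo-2-(methoxymethoxy)benzene | COCOc1ccccc1Br | starting material
13 | [2-(methoxymethoxy)phenyl]lithium | [Li]c1ccccc1OCOC | intermediate
14 | chloro[2-(methoxymethoxy)phenyl]zinc | Cl[Zn]c1ccccc1OCOC | intermediate
15 | {[(2S)-6-methoxy-5,7-bis(methoxymethoxy)-2-[2-(methoxymethoxy)phenyl]-8-(3-methylbut-2-en-1-yl)-2H-chromen-4-yl]oxy}trimethylsilane | COc1c(OCOC)c(CC=C(C)C)c2c(c1OCOC)C(O[Si](C)(C)C)=C[C@@H](c1ccccc1OCOC)O2 | intermediate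
16 | (2R,3R,4R)-3,4-epoxy-6-methoxy-5,7-bis(methoxymethoxy)-2-[2-(methoxymethoxy)phenyl]-8-(3-methylbut-2-en-1-yl)-4-(trimethylsilyloxy)chromane (oxirane oxygen anti to the C2 aryl group) | COc1c(OCOC)c(CC=C(C)C)c2c(c1OCOC)[C@]3(O[Si](C)(C)C)O[C@@H]3[C@@H](c1ccccc1OCOC)O2 | intermediate
17 | (2R,3R)-3-hydroxy-6-methoxy-5,7-bis(methoxymethoxy)-2-[2-(methoxymethoxy)phenyl]-8-(3-methylbut-2-en-1-yl)-2,3-dihydro-4H-chromen-4-one | COc1c(OCOC)c(CC=C(C)C)c2c(c1OCOC)C(=O)[C@H](O)[C@@H](c1ccccc1OCOC)O2 | intermediate
18 | floranol, (2R,3R)-3,5,7-trihydroxy-2-(2-hydroxyphenyl)-6-methoxy-8-(3-methylbut-2-en-1-yl)-2,3-dihydro-4H-chromen-4-one | COc1c(O)c(CC=C(C)C)c2c(c1O)C(=O)[C@H](O)[C@@H](c1ccccc1O)O2 | target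

**Step count**
Total steps: 8. Longest linear sequence: 8 (steps 1–8; 12 is purchased).

**Steps most likely to fail**

Step 7 (Proposed new method). The aryl transfer to the electron-rich, peri-substituted chromone may be sluggish. A racemic background pathway through a Lewis-acid-generated 4-siloxybenzopyrylium ion may erode the enantioselectivity, Me3SiCl/ZnCl2 may strip MOM groups, and the enol silane may not survive the solvent switch. In that case the arylation is decoupled from the trapping. Setting out from 11, a Rh(I)/chiral diene-catalysed asymmetric 1,4-addition of 2-(methoxymethoxy)phenylboronic acid (COCOc1ccccc1B(O)O; aq. KOH, dioxane/H2O, 50 °C), the established arylboronic acid addition to chromones, should give the (2S)-flavanone F1. Kinetic enolisation of F1 with in situ silylation (LiHMDS, Me3SiCl, THF, −78 °C) should then give enol silane 15, where the route is rejoined for the dioxirane oxidation and hydrolysis to 17.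

Step 8. The acid may promote cyclisation of the prenyl chain onto the freed 7-hydroxyl, HCl addition to the olefin, or C2 epimerisation through ring opening assisted by the 2′-hydroxyl. The alternative avoids Brønsted acid by a non-protic protecting-group exchange. Setting out from 17, Me3SiOTf and 2,2′-bipyridyl (CH2Cl2, 0 °C) should convert the aryl MOM ethers, through bipyridinium acetal salts, into aryl silyl ethers and silylate the 3-hydroxyl, giving the tetrakis(trimethylsilyl) ether F2. Hydrolysis of F2 in aqueous THF at pH 5 (citrate buffer, 0 °C) should then release 18.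

Step 3. The phenoxide may attack the primary π-allyl terminus, or palladium may isomerise the tertiary ether to the linear O-prenyl ether, whose Claisen rearrangement would deliver a 1,1-dimethylallyl group; the tertiary ether may also ionise. The alternative builds the tertiary ether without a π-allyl intermediate. Setting out from 4, copper-catalysed alkylation with 3-chloro-3-methylbut-1-yne (CuCl2 cat., DBU, MeCN, 0 °C) should give the aryl 1,1-dimethylpropargyl ether F3. Lindlar semihydrogenation of F3 (H2, Pd/CaCO3–Pb, quinoline, EtOAc) should then give ether 5, which is heated in toluene as in step 3 to reach 6.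

**Further compounds**
F1 | step 7 | (2S)-6-methoxy-5,7-bis(methoxymethoxy)-2-[2-(methoxymethoxy)phenyl]-8-(3-methylbut-2-en-1-yl)-2,3-dihydro-4H-chromen-4-one | COc1c(OCOC)c(CC=C(C)C)c2c(c1OCOC)C(=O)C[C@@H](c1ccccc1OCOC)O2
F2 | step 8 | (2R,3R)-6-methoxy-8-(3-methylbut-2-en-1-yl)-3,5,7-tris(trimethylsilyloxy)-2-[2-(trimethylsilyloxy)phenyl]-2,3-dihydro-4H-chromen-4-one | COc1c(O[Si](C)(C)C)c(CC=C(C)C)c2c(c1O[Si](C)(C)C)C(=O)[C@H](O[Si](C)(C)C)[C@@H](c1ccccc1O[Si](C)(C)C)O2
F3 | step 3 | 2-methoxy-1,3-bis(methoxymethoxy)-5-[(2-methylbut-3-yn-2-yl)oxy]benzene | COc1c(OCOC)cc(OC(C)(C)C#C)cc1OCOC
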